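**Retrosynthetic overview** (spiro[4.5]decane locants: C5 spiro; C6 alkene carbon bearing CH2O; C7 alkene CH; C8, C9 carbinol carbons; C10 CHMe; C1/C4 ring CH2; C2 ring CH bearing the lactone α-carbon; C3 ring CH–O)
1. Target 26 ← lactol oxidation, acid opening of a vinyl epoxide (trans-diol), Mitsunobu angeloylation and ester reduction ← spiro vinyl-epoxide enoate 21, with the α-methylene lactone masked as a mixed acetal.
2. Key disconnection: C6–C7 and C8–C9 of the cyclohexene are made together from sulfinyl ester aldehyde 17 and a two-carbon vinylsulfonium salt (conjugate addition, ylide epoxidation, sulfoxide elimination).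
3. Enabling feature: the quaternary spiro carbon C5 holds the acidic C6–H and the C9 aldehyde at the ends of the four-carbon chain C6–C5–C10–C9 and has no hydrogen of its own; the C6=C7–C8(OH)–C9(OH) unit of the six-membered ring is the retron of a vinyl epoxide.
4. C5 and C10: two enolate alkylations of (R)-β-methyl-γ-butyrolactone 1, each anti to methyl; the lactone carbonyl becomes C1; aldol cyclopentenone, CBS reduction and vinyl-radical cyclisation build the cis-fused methylene tetrahydrofuran.
5. Ring order: cyclopentene (step 7), tetrahydrofuran (step 10), cyclohexene with oxirane (step 14); the lactone carbonyl comes last (step 18).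

Key step: step 14

Assumption: (R)-4-methyldihydrofuran-2(3H)-one 1 is taken as a commercial enantiopure building block.

Step 1
Reactants: 1 (R)-4-methyldihydrofuran-2(3H)-one; 2 3-bromo-2-methylprop-1-ene
Product: 3 (3R,4R)-4-methyl-3-(2-methylprop-2-en-1-yl)dihydrofuran-2(3H)-one
Conditions: LiN(iPr)2, THF, −78 °C; then 2, −78 → −30 °C
Reagents that add atoms: none
Why: Lithium enolate alkylation of a γ-lactone, in which the methallyl group should enter anti to the neighbouring 4-methyl group (1,2-induction), although this centre is re-enolised in step 2.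

Step 2
Reactants: 3 (3R,4R)-4-methyl-3-(2-methylprop-2-en-1-yl)dihydrofuran-2(3H)-one; 4 tert-butyl bromoacetate
Product: 5 tert-butyl 2-[(3R,4R)-4-methyl-3-(2-methylprop-2-en-1-yl)-2-oxotetrahydrofuran-3-yl]acetate
Conditions: LiN(iPr)2, THF/DMPU, −78 °C; then 4, −78 → −20 °C
Reagents that add atoms: none
Why: A second enolate alkylation creates the quaternary carbon (future spiro C5), and because the electrophile should again approach anti to the 4-methyl group the methallyl arm ends cis and the acetate arm trans to methyl, which fixes C5 relative to C10.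

Step 3
Reactants: 5 tert-butyl 2-[(3R,4R)-4-methyl-3-(2-methylprop-2-en-1-yl)-2-oxotetrahydrofuran-3-yl]acetate
Product: 6 tert-butyl 2-[(3R,4R)-2-hydroxy-4-methyl-3-(2-methylprop-2-en-1-yl)tetrahydrofuran-3-yl]acetate (lactol)
Conditions: iBu2AlH (1.1 equiv), CH2Cl2, −78 °C
Reagents that add atoms: none
Why: Partial reduction of a γ-lactone to the lactol at low temperature, where the hindered tert-butyl ester should survive and only an inconsequential anomeric centre is formed.

Step 4
Reactants: 6 tert-butyl 2-[(3R,4R)-2-hydroxy-4-methyl-3-(2-methylprop-2-en-1-yl)tetrahydrofuran-3-yl]acetate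
Product: 7 tert-butyl (3S)-3-ethenyl-3-[(2R)-1-hydroxypropan-2-yl]-5-methylhex-5-enoate
Conditions: Ph3PCH3Br, KOtBu, THF, 0 °C → rt
Reagents that add atoms: methyltriphenylphosphonium bromide, C[P+](c1ccccc1)(c1ccccc1)c1ccccc1.[Br-]
Why: Wittig methylenation of the open hydroxy aldehyde form of the lactol turns the former lactone carbonyl (C1) into a vinyl group and frees the primary alcohol without touching a stereocentre.

Step 5
Reactants: 7 tert-butyl (3S)-3-ethenyl-3-[(2R)-1-hydroxypropan-2-yl]-5-methylhex-5-enoate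
Product: 8 tert-butyl (3S)-3-[(2R)-1-{[tert-butyl(dimethyl)silyl]oxy}propan-2-yl]-3-ethenyl-5-methylhex-5-enoate
Conditions: tBuMe2SiCl, imidazole, DMF, rt
Reagents that add atoms: tert-butyldimethylsilyl chloride, CC(C)(C)[Si](C)(C)Cl
Why: Standard silylation of the primary alcohol, needed so that it cannot add in oxa-Michael fashion to the enone made in step 7.

Step 6
Reactants: 8 tert-butyl (3S)-3-[(2R)-1-{[tert-butyl(dimethyl)silyl]oxy}propan-2-yl]-3-ethenyl-5-methylhex-5-enoate
Product: 9 tert-butyl (3R)-3-[(2R)-1-{[tert-butyl(dimethyl)silyl]oxy}propan-2-yl]-3-formyl-5-oxohexanoate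
Conditions: O3, CH2Cl2/MeOH, −78 °C; then Me2S, −78 °C → rt
Reagents that add atoms: ozone, [O-][O+]=O
Why: Ozonolysis with reductive work-up cleaves both terminal alkenes at once and gives the non-enolisable aldehyde on the quaternary carbon together with the methyl ketone.

Step 7
Reactants: 9 tert-butyl (3R)-3-[(2R)-1-{[tert-butyl(dimethyl)silyl]oxy}propan-2-yl]-3-formyl-5-oxohexanoate
Product: 10 tert-butyl 2-[(1S)-1-[(2R)-1-{[tert-butyl(dimethyl)silyl]oxy}propan-2-yl]-4-oxocyclopent-2-en-1-yl]acetate
Conditions: KOH (0.2 equiv), MeOH, 0 °C → rt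
Reagents that add atoms: none
Why: Intramolecular aldol condensation of a 1,4-keto aldehyde (5-enolexo closure of the methyl ketone onto the aldehyde) should give the 4,4-disubstituted cyclopent-2-enone with the ketone at C3 and the quaternary centre untouched.

Step 8
Reactants: 10 tert-butyl 2-[(1S)-1-[(2R)-1-{[tert-butyl(dimethyl)silyl]oxy}propan-2-yl]-4-oxocyclopent-2-en-1-yl]acetate
Product: 11 tert-butyl 2-[(1S,4R)-1-[(2R)-1-{[tert-butyl(dimethyl)silyl]oxy}propan-2-yl]-4-hydroxycyclopent-2-en-1-yl]acetate
Conditions: (S)-1-methyl-3,3-diphenyltetrahydro-1H,3H-pyrrolo[1,2-c][1,3,2]oxazaborole (0.2 equiv), BH3·SMe2, THF, −30 °C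
Reagents that add atoms: none
Why: Corey–Bakshi–Shibata reduction, in which the catalyst (alkene arm of the enone taken as the large group) should deliver hydride to the face that gives the (R)-carbinol at C3, so that the hydroxyl is cis to the CH2CO2tBu arm under reagent control.

Step 9
Reactants: 11 tert-butyl 2-[(1S,4R)-1-[(2R)-1-{[tert-butyl(dimethyl)silyl]oxy}propan-2-yl]-4-hydroxycyclopent-2-en-1-yl]acetate; 12 methoxyallene
Product: 13 tert-butyl 2-[(1S,4R)-1-[(2R)-1-{[tert-butyl(dimethyl)silyl]oxy}propan-2-yl]-4-[(2-iodo-1-methoxyprop-2-en-1-yl)oxy]cyclopent-2-en-1-yl]acetate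
Conditions: N-iodosuccinimide, CH2Cl2, −40 → 0 °C
Reagents that add atoms: N-iodosuccinimide, O=C1CCC(=O)N1I
Why: Iodoalkoxylation of the alkoxyallene (iodonium attack at the central allene carbon, capture of the oxocarbenium ion by the allylic alcohol) should give the 2-iodoallyl mixed acetal as inconsequential acetal epimers.

Step 10
Reactants: 13 tert-butyl 2-[(1S,4R)-1-[(2R)-1-{[tert-butyl(dimethyl)silyl]oxy}propan-2-yl]-4-[(2-iodo-1-methoxyprop-2-en-1-yl)oxy]cyclopent-2-en-1-yl]acetate
Product: 14 tert-butyl 2-{2-methoxy-3-methylidene-5-[(2R)-1-{[tert-butyl(dimethyl)silyl]oxy}propan-2-yl]hexahydro-2H-cyclopenta[b]furan-5-yl}acetate (cis-fused)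
Conditions: Bu3SnH, 2,2'-azobis(2-methylpropionitrile) (cat.), benzene, 80 °C, slow addition
Reagents that add atoms: none
Why: Ueno–Stork-type radical cyclisation in which the vinyl radical closes 5-exo-trig onto the nearer alkene carbon (C2) from the face of the oxygen tether, so the new C–C bond is cis to the C3 oxygen, and the resulting C1 radical is reduced by the stannane.

Step 11
Reactants: 14 tert-butyl 2-{2-methoxy-3-methylidene-5-[(2R)-1-{[tert-butyl(dimethyl)silyl]oxy}propan-2-yl]hexahydro-2H-cyclopenta[b]furan-5-yl}acetate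
Product: 15 tert-butyl 2-{2-methoxy-3-methylidene-5-[(2R)-1-{[tert-butyl(dimethyl)silyl]oxy}propan-2-yl]hexahydro-2H-cyclopenta[b]furan-5-yl}-2-(phenylsulfinyl)acetate
Conditions: LiN(iPr)2 (2.2 equiv), THF, −78 °C; then PhS(O)OMe, −78 → 0 °C
Reagents that add atoms: methyl benzenesulfinate, COS(=O)c1ccccc1
Why: Sulfinylation of the ester lithium enolate with a sulfinate ester installs the group that activates C6–H and later leaves, the new carbon and sulfur stereocentres being formed as a mixture that is erased in step 14.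

Step 12
Reactants: 15 tert-butyl 2-{2-methoxy-3-methylidene-5-[(2R)-1-{[tert-butyl(dimethyl)silyl]oxy}propan-2-yl]hexahydro-2H-cyclopenta[b]furan-5-yl}-2-(phenylsulfinyl)acetate
Product: 16 tert-butyl 2-{5-[(2R)-1-hydroxypropan-2-yl]-2-methoxy-3-methylidenehexahydro-2H-cyclopenta[b]furan-5-yl}-2-(phenylsulfinyl)acetate
Conditions: Bu4NF, THF, 0 °C
Reagents that add atoms: none
Why: Fluoride cleavage of the primary silyl ether, which should leave acetal, ester and sulfoxide untouched.

Step 13
Reactants: 16 tert-butyl 2-{5-[(2R)-1-hydroxypropan-2-yl]-2-methoxy-3-methylidenehexahydro-2H-cyclopenta[b]furan-5-yl}-2-(phenylsulfinyl)acetate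
Product: 17 tert-butyl 2-{2-methoxy-3-methylidene-5-[(2R)-1-oxopropan-2-yl]hexahydro-2H-cyclopenta[b]furan-5-yl}-2-(phenylsulfinyl)acetate
Conditions: Dess–Martin periodinane, CH2Cl2, 0 °C → rt
Reagents that add atoms: none
Why: Dess–Martin oxidation gives the aldehyde under near-neutral conditions that should not epimerise the α-methyl centre (C10).

Step 14
Reactants: 17 tert-butyl 2-{2-methoxy-3-methylidene-5-[(2R)-1-oxopropan-2-yl]hexahydro-2H-cyclopenta[b]furan-5-yl}-2-(phenylsulfinyl)acetate; 18 diphenyl(vinyl)sulfonium trifluoromethanesulfonate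
Product: 21 spiro vinyl-epoxide enoate (tert-butyl ester), via sulfonium ylide 19 (not isolated), via epoxy sulfoxide 20 (not isolated)
Conditions: LiCl, iPr2NEt, MeCN, 0 °C → rt; then 80 °C
Reagents that add atoms: none
Why: Proposed new method: chelation-assisted soft enolisation (LiCl/amine, as used for Horner–Wadsworth–Emmons olefination of base-sensitive aldehydes) should ionise only C6–H of the sulfinyl ester, the carbanion adds to the vinylsulfonium salt (bond C6–C7) to give ylide 19, the ylide carbon attacks the C9 aldehyde (bond C8–C9) and the betaine collapses to the epoxide 20 with loss of Ph2S, and warming then causes syn-elimination of PhSOH towards C7, the only carbon with a β-hydrogen, to unveil the C6=C7 alkene. The closest known reaction type is the annulation of nitrogen- or oxygen-nucleophile-tethered aldehydes and ketones with vinylsulfonium salts to epoxide-fused heterocycles (conjugate addition, then Johnson–Corey–Chaykovsky epoxidation), here extended to a carbon acid and coupled to a sulfoxide thermolysis. The six-membered carbocycle closes by 6-exo-trig attack of the ylide on the aldehyde and the oxirane by 3-exo-tet displacement of diphenyl sulfide. The C9 configuration is controlled by the C10 methyl group in a chair transition state with methyl and the aldehyde oxygen both equatorial (an axial oxygen would clash with the axial ring CH2 on the spiro carbon), so the epoxide oxygen should end trans to methyl, and C8 follows because the epoxide must be cis-fused. The step needs C-alkylation at C6 without enolisation of the aldehyde and without quenching of the ylide, which is secured by the lithium-chelated sulfinyl ester being the only readily ionised site, by the quaternary spiro carbon (no α-hydrogen, no alternative β-hydrogen) and by the absence of any acidic hydrogen at C6 once it is alkylated.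

Step 15
Reactants: 21 spiro vinyl-epoxide enoate (tert-butyl ester)
Product: 22 spiro epoxy allylic alcohol
Conditions: iBu2AlH (4 equiv), CH2Cl2, −78 → −40 °C
Reagents that add atoms: none
Why: iBu2AlH reduction of the enoate to the primary allylic alcohol at low temperature, where the epoxide and the mixed acetal should survive.

Step 16
Reactants: 22 spiro epoxy allylic alcohol; 23 angelic acid
Product: 24 spiro epoxy angelate
Conditions: PPh3, diisopropyl azodicarboxylate, THF, 0 °C → rt
Reagents that add atoms: none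
Why: Mitsunobu esterification, in which the carboxylate attacks the activated primary allylic alcohol, so the acid is never converted into an acylating agent and the (Z)-geometry of the angelate should be kept.

Step 17
Reactants: 24 spiro epoxy angelate
Product: 25 lactol diol
Conditions: HClO4 (cat.), THF/H2O, 0 °C
Reagents that add atoms: water, O
Why: Acid-catalysed hydrolysis in which water should open the vinyl epoxide at the allylic carbon C8 with inversion (trans-diol, C9–O retained) while the mixed acetal is hydrolysed to the lactol in the same pot.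

Step 18
Reactants: 25 lactol diol
Product: 26 CNP0224912.1 (target)
Conditions: 2,2,6,6-tetramethylpiperidine-1-oxyl (cat.), PhI(OAc)2, CH2Cl2, rt
Reagents that add atoms: none
Why: Oxoammonium-mediated oxidation of the lactol to the α-methylene-γ-butyrolactone, which should be much faster for a hemiacetal than for the two secondary alcohols.

**Compound list**
1 | (R)-4-methyldihydrofuran-2(3H)-one | O=C1C[C@@H](C)CO1 | starting material
2 | 3-bromo-2-methylprop-1-ene (methallyl bromide) | C=C(C)CBr | starting material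
3 | (3R,4R)-4-methyl-3-(2-methylprop-2-en-1-yl)dihydrofuran-2(3H)-one (methallyl trans to methyl) | C=C(C)C[C@H]1C(=O)OC[C@@H]1C | intermediate
4 | tert-butyl bromoacetate | BrCC(=O)OC(C)(C)C | starting material
5 | tert-butyl 2-[(3R,4R)-4-methyl-3-(2-methylprop-2-en-1-yl)-2-oxotetrahydrofuran-3-yl]acetate (methallyl cis to methyl) | C=C(C)C[C@@]1(C(=O)OC[C@@H]1C)CC(=O)OC(C)(C)C | intermediate
6 | tert-butyl 2-[(3R,4R)-2-hydroxy-4-methyl-3-(2-methylprop-2-en-1-yl)tetrahydrofuran-3-yl]acetate (lactol; both anomers) | C=C(C)C[C@@]1(C(O)OC[C@@H]1C)CC(=O)OC(C)(C)C | intermediate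
7 | tert-butyl (3S)-3-ethenyl-3-[(2R)-1-hydroxypropan-2-yl]-5-methylhex-5-enoate | C=C(C)C[C@@](C=C)(CC(=O)OC(C)(C)C)[C@@H](C)CO | intermediate
8 | tert-butyl (3S)-3-[(2R)-1-{[tert-butyl(dimethyl)silyl]oxy}propan-2-yl]-3-ethenyl-5-methylhex-5-enoate | C=C(C)C[C@@](C=C)(CC(=O)OC(C)(C)C)[C@@H](C)CO[Si](C)(C)C(C)(C)C | intermediate
9 | tert-butyl (3R)-3-[(2R)-1-{[tert-butyl(dimethyl)silyl]oxy}propan-2-yl]-3-formyl-5-oxohexanoate | CC(=O)C[C@@](C=O)(CC(=O)OC(C)(C)C)[C@@H](C)CO[Si](C)(C)C(C)(C)C | intermediate
10 | tert-butyl 2-[(1S)-1-[(2R)-1-{[tert-butyl(dimethyl)silyl]oxy}propan-2-yl]-4-oxocyclopent-2-en-1-yl]acetate | O=C1C[C@@](C=C1)(CC(=O)OC(C)(C)C)[C@@H](C)CO[Si](C)(C)C(C)(C)C | intermediate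
11 | tert-butyl 2-[(1S,4R)-1-[(2R)-1-{[tert-butyl(dimethyl)silyl]oxy}propan-2-yl]-4-hydroxycyclopent-2-en-1-yl]acetate (OH cis to the CH2CO2tBu arm) | O[C@@H]1C[C@@](C=C1)(CC(=O)OC(C)(C)C)[C@@H](C)CO[Si](C)(C)C(C)(C)C | intermediate
12 | methoxyallene (1-methoxypropa-1,2-diene) | C=C=COC | starting material
13 | tert-butyl 2-[(1S,4R)-1-[(2R)-1-{[tert-butyl(dimethyl)silyl]oxy}propan-2-yl]-4-[(2-iodo-1-methoxyprop-2-en-1-yl)oxy]cyclopent-2-en-1-yl]acetate (acetal epimers) | COC(O[C@@H]1C[C@@](C=C1)(CC(=O)OC(C)(C)C)[C@@H](C)CO[Si](C)(C)C(C)(C)C)C(I)=C | intermediate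
14 | tert-butyl 2-{2-methoxy-3-methylidene-5-[(2R)-1-{[tert-butyl(dimethyl)silyl]oxy}propan-2-yl]hexahydro-2H-cyclopenta[b]furan-5-yl}acetate (cis ring fusion; CH2CO2tBu arm on the face of the furan ring; acetal epimers) | C=C1C(OC)O[C@@H]2C[C@@](C[C@H]12)(CC(=O)OC(C)(C)C)[C@@H](C)CO[Si](C)(C)C(C)(C)C | intermediate
15 | 2-(phenylsulfinyl) derivative of 14 (mixture at the sulfinyl-bearing carbon and at sulfur) | C=C1C(OC)O[C@@H]2C[C@@](C[C@H]12)(C(S(=O)c1ccccc1)C(=O)OC(C)(C)C)[C@@H](C)CO[Si](C)(C)C(C)(C)C | intermediate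
16 | tert-butyl 2-{5-[(2R)-1-hydroxypropan-2-yl]-2-methoxy-3-methylidenehexahydro-2H-cyclopenta[b]furan-5-yl}-2-(phenylsulfinyl)acetate | C=C1C(OC)O[C@@H]2C[C@@](C[C@H]12)(C(S(=O)c1ccccc1)C(=O)OC(C)(C)C)[C@@H](C)CO | intermediate
17 | tert-butyl 2-{2-methoxy-3-methylidene-5-[(2R)-1-oxopropan-2-yl]hexahydro-2H-cyclopenta[b]furan-5-yl}-2-(phenylsulfinyl)acetate | C=C1C(OC)O[C@@H]2C[C@@](C[C@H]12)(C(S(=O)c1ccccc1)C(=O)OC(C)(C)C)[C@@H](C)C=O | intermediate
18 | diphenyl(vinyl)sulfonium trifluoromethanesulfonate | C=C[S+](c1ccccc1)c1ccccc1.[O-]S(=O)(=O)C(F)(F)F | starting material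
19 | sulfonium ylide formed by addition of the C6 carbanion of 17 to 18 | C=C1C(OC)O[C@@H]2C[C@@](C[C@H]12)(C(C[CH-][S+](c1ccccc1)c1ccccc1)(S(=O)c1ccccc1)C(=O)OC(C)(C)C)[C@@H](C)C=O | intermediate
20 | spiro epoxy sulfoxide: tert-butyl 8,9-epoxy-10-methyl-6-(phenylsulfinyl)spiro[4.5]decane-6-carboxylate with the 2-methoxy-3-methylidene tetrahydrofuran cis-fused at C2–C3 (epoxide trans to the C10 methyl) | C=C1C(OC)O[C@@H]2C[C@@]3(C[C@H]12)C(S(=O)c1ccccc1)(C(=O)OC(C)(C)C)C[C@H]4O[C@H]4[C@@H]3C | intermediate
21 | spiro vinyl-epoxide enoate: tert-butyl 8,9-epoxy-10-methylspiro[4.5]dec-6-ene-6-carboxylate with the 2-methoxy-3-methylidene tetrahydrofuran cis-fused at C2–C3 (epoxide trans to the C10 methyl) | C=C1C(OC)O[C@@H]2C[C@@]3(C[C@H]12)C(C(=O)OC(C)(C)C)=C[C@H]4O[C@H]4[C@@H]3C | intermediate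
22 | spiro epoxy allylic alcohol: the 6-(hydroxymethyl) compound from 21 | C=C1C(OC)O[C@@H]2C[C@@]3(C[C@H]12)C(CO)=C[C@H]4O[C@H]4[C@@H]3C | intermediate
23 | angelic acid ((Z)-2-methylbut-2-enoic acid) | C/C=C(/C)C(=O)O | starting material
24 | spiro epoxy angelate: the (Z)-2-methylbut-2-enoate of 22 | C=C1C(OC)O[C@@H]2C[C@@]3(C[C@H]12)C(COC(=O)/C(C)=C\C)=C[C@H]4O[C@H]4[C@@H]3C | intermediate
25 | lactol diol: the (8S,9S)-trans-diol angelate with the lactone at the lactol oxidation level (lactol epimers) | C=C1C(O)O[C@@H]2C[C@@]3(C[C@H]12)C(COC(=O)/C(C)=C\C)=C[C@H](O)[C@@H](O)[C@@H]3C | intermediate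
26 | CNP0224912.1: angelate of the (8S,9S)-dihydroxy-(10R)-methylspiro[4.5]dec-6-ene-6-methanol, (5R)-spiro, carrying the cis-fused α-methylene-γ-butyrolactone on C2 (R) and C3 (R) | C=C1C(=O)O[C@@H]2C[C@@]3(C[C@H]12)C(COC(=O)/C(C)=C\C)=C[C@H](O)[C@@H](O)[C@@H]3C | target

**Step count and risks**
Total: 18 steps. Longest linear sequence: 18 steps (1 → 26); the route is fully linear.

Step 14 (Proposed new method). The conjugate addition of the carbanion, which is flanked by the quaternary spiro carbon, may be too slow, so that the vinylsulfonium salt is consumed otherwise. The ylide may also be quenched by proton transfer from the aldehyde α-position before it closes the ring, and the ring closure may show poor facial selectivity. The fallback makes the two bonds one after the other with known reactions and sets out from 17. CH2=CHMgBr (2.2 equiv, CeCl3, THF, −78 °C) should add to the aldehyde (bond C8–C9) to give the allylic alcohol F1. ClCO2Me and pyridine should give the allylic methyl carbonate F2. Pd(PPh3)4 with NaH in THF at 60 °C should bring about an intramolecular Tsuji–Trost alkylation, the sulfinyl ester carbanion attacking the far terminus of the π-allyl unit (bond C6–C7, six-membered ring), to give the spiro cyclohexene sulfoxide F3. Heating in toluene at 100 °C should eliminate PhSOH to the cyclohexa-1,3-diene ester F4. 3-Chloroperbenzoic acid (CH2Cl2, 0 °C) should epoxidise the alkene remote from the ester, anti to the C10 methyl group, and the fallback comes back to the route at 21.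

Step 8. The hydride delivery may show poor facial selectivity, because the alkene arm and the CH2 arm of the enone differ little in size and the substrate may oppose the catalyst. The fallback sets out from 10 and replaces reagent control by reduction and inversion. NaBH4 with CeCl3 in MeOH at −78 °C (Luche reduction) should give 11 together with its carbinol epimer F5. After separation, F5 is inverted by a Mitsunobu reaction (4-nitrobenzoic acid, PPh3, diisopropyl azodicarboxylate) to the 4-nitrobenzoate F6. K2CO3 in MeOH then comes back to the route at 11.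

Step 17. The protonated vinyl epoxide may ionise to an allyl cation, with loss of regio- and stereocontrol (cis-diol, 1,4-diol) and participation of the neighbouring angelate carbonyl. The fallback sets out from 21 and opens the epoxide before reduction and acylation. Acetate (NaOAc, AcOH, DMF, 60 °C) should attack the allylic carbon C8 of the electron-poor epoxy enoate in SN2 fashion to give the trans hydroxy acetate F7. iBu2AlH (CH2Cl2, −78 → 0 °C) should reduce both esters to the triol F8. Mitsunobu esterification with 23 at the primary allylic hydroxyl should give the angelate diol F9. Pyridinium p-toluenesulfonate in wet acetone should hydrolyse only the mixed acetal, and the fallback comes back to the route at 25.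

Further compounds
F1 | step 14 | allylic alcohol from vinyl addition to 17 (carbinol epimers) | C=C1C(OC)O[C@@H]2C[C@@](C[C@H]12)(C(S(=O)c1ccccc1)C(=O)OC(C)(C)C)[C@@H](C)C(O)C=C
F2 | step 14 | allylic methyl carbonate of F1 | C=C1C(OC)O[C@@H]2C[C@@](C[C@H]12)(C(S(=O)c1ccccc1)C(=O)OC(C)(C)C)[C@@H](C)C(OC(=O)OC)C=C
F3 | step 14 | spiro cyclohexene sulfoxide: tert-butyl 10-methyl-6-(phenylsulfinyl)spiro[4.5]dec-8-ene-6-carboxylate with the fused methoxy methylidene tetrahydrofuran | C=C1C(OC)O[C@@H]2C[C@@]3(C[C@H]12)C(S(=O)c1ccccc1)(C(=O)OC(C)(C)C)CC=C[C@@H]3C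
F4 | step 14 | spiro cyclohexa-1,3-diene ester: tert-butyl 10-methylspiro[4.5]deca-6,8-diene-6-carboxylate with the fused methoxy methylidene tetrahydrofuran | C=C1C(OC)O[C@@H]2C[C@@]3(C[C@H]12)C(C(=O)OC(C)(C)C)=CC=C[C@@H]3C
F5 | step 8 | carbinol epimer of 11 (OH trans to the CH2CO2tBu arm) | O[C@H]1C[C@@](C=C1)(CC(=O)OC(C)(C)C)[C@@H](C)CO[Si](C)(C)C(C)(C)C
F6 | step 8 | 4-nitrobenzoate of 11 | O=C(O[C@@H]1C[C@@](C=C1)(CC(=O)OC(C)(C)C)[C@@H](C)CO[Si](C)(C)C(C)(C)C)c1ccc(cc1)[N+](=O)[O-]
F7 | step 17 | trans hydroxy acetate: tert-butyl 8-acetoxy-9-hydroxy enoate from 21 | C=C1C(OC)O[C@@H]2C[C@@]3(C[C@H]12)C(C(=O)OC(C)(C)C)=C[C@H](OC(C)=O)[C@@H](O)[C@@H]3C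
F8 | step 17 | triol: 6-(hydroxymethyl)-8,9-trans-diol with the mixed acetal intact | C=C1C(OC)O[C@@H]2C[C@@]3(C[C@H]12)C(CO)=C[C@H](O)[C@@H](O)[C@@H]3C
F9 | step 17 | angelate diol with the mixed acetal intact | C=C1C(OC)O[C@@H]2C[C@@]3(C[C@H]12)C(COC(=O)/C(C)=C\C)=C[C@H](O)[C@@H](O)[C@@H]3C
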